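(The rate constants were drawn at random within sensible limits.)

The number to carry here is 3.75, the supply number: the charges of solid reagent that could dissolve within the time if partner in solution stayed at zero, reckoned as dissolution coefficient times solubility times time, over the charge. Solid reagent dissolves to partner, partner binds free catalyst, the bound catalyst takes up substrate, and the cycle releases product, which crystallises.

| flask | substrate | solid reagent | free catalyst | temperature | time |
|---|---|---|---|---|---|
| Friday's | 0.50 mM | 0.400 mM | 25 µM | 0 °C | 10 min |
| Tuesday's | 0.50 mM | 0.400 mM | 25 µM | 40 °C | 10 min |
| Sunday's | 0.50 mM | 0.400 mM | 25 µM | 60 °C | 10 min |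
| Wednesday's | 0.50 mM | 0.400 mM | 25 µM | 20 °C | 10 min |

- which flask leads in amount of product, in percent of the substrate charged ("all alike" within 1.5 percentage points) (Friday's / Tuesday's / Sunday's / Wednesday's / all alike)
- how much product is there at the end, in percent of the substrate charged: Friday's
- how much product is there at the end, in percent of the substrate charged: Tuesday's
- how much product is there at the end, in percent of the substrate charged: Sunday's
- how much product is there at the end, in percent of the substrate charged: Wednesday's

- amounts and yields of product count crystals too
- given per volume of solution although it is solid: crystals, solid reagent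
- constants are those at 0 °C; use the activation energies and enthalpies for any other temperature
- at the start none of the solid reagent is in solution

    partner + free catalyst ⇌ catalyst intermediate A (K1 = 3900 M⁻¹, k1 = 2100 M⁻¹ s⁻¹, Ea1 = 39.0 kJ mol⁻¹, ΔH1 = −12.0 kJ mol⁻¹)
    substrate + catalyst intermediate A → catalyst intermediate B (k2 = 2300 M⁻¹ s⁻¹, Ea2 = 36.0 kJ mol⁻¹)
    catalyst intermediate B → catalyst intermediate C (k3 = 0.85 s⁻¹, Ea3 = 66.0 kJ mol⁻¹)
    catalyst intermediate C → free catalyst + product (k4 = 78 s⁻¹, Ea4 = 50.0 kJ mol⁻¹)
    crystals ⇌ product, rate k5*(cs5 - [product]) while solid is left; crystals form when [product] > cs5 (cs5 = 0.025 mM, k5 = 5.6 s⁻¹)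
    solid reagent ⇌ partner, rate k6*(cs6 - [partner]) while solid is left; crystals form when [partner] > cs6 (cs6 = 0.051 mM, k6 = 0.049 s⁻¹)
    (constants at 0 °C)

Each turn of the cycle uses one partner and one substrate, so solid reagent is the limiting reagent and the yield stops at a fraction 0.800 of the substrate. A supply number above one says the whole charge can arrive in time, so you read the outcome as that cap. The number carries no temperature, so it stands for each flask.

Was one number enough? Dissolving slows as partner builds up, so the catalyst has to carry partner away. Take partner as steady, with dissolving equal to capture by free catalyst. With all catalyst free, capture runs at 0.0525 s⁻¹, but in Friday's, at 0 °C, catalyst intermediate A falls back at 0.538 s⁻¹ and goes on with the substrate charge at 1.15 s⁻¹, so a fraction 0.681 of captures count. Net capture of 0.0358 s⁻¹ is slower than dissolving at 0.049 s⁻¹, so in Friday's dissolving keeps a fraction 0.422 of its full pace, reckoned with the starting substrate and free catalyst. That leaves 1.58 charges, still above one. At 20 °C, 40 °C and 60 °C, forward capture quickens with 39.0 kJ mol⁻¹, so I put every flask at the cap and call them alike.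

The forecast also says all alike, reasoning that “its dissolution has no temperature dependence”. It gives Friday's 78.5% (range 74% to 80%), a little under my cap, Wednesday's 80%, Tuesday's 80% and Sunday's 80%.

The simulation gives all alike: Friday's 79.4%, Wednesday's 80.0%, Tuesday's 80.0% and Sunday's 80.0%.

Sunday's stops at 80.0% because the solid reagent runs short, standing at 0% at the end; with that shortage taken away, Sunday's reaches 100%. Now scale the supply number by the partner actually read. In Friday's at 5.00 min, partner stands at 0.668 of its solubility, which leaves 1.25 charges, above one. In a flask like Friday's kept at −15 °C, partner at the end stands at 0.836 of its solubility, which leaves 0.613, below one. That flask ends with 22.3% of its solid reagent undissolved and product at 52.7%.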